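The numbers of this flask come from no measurement.

You call this flask slow, suspect the feed of Q from the gas E, and want a quick number, so here are the terms before my reply.

    Z.Q → D (k1 = 0.032 min⁻¹)
    Z + Q → Z.Q, rate k2*[Z]*[Q]^0.5 (k2 = 0.40 L⁰·⁵ mol⁻⁰·⁵ min⁻¹)
    Z ⇌ J (K3 = 1.9, k3 = 0.035 min⁻¹)
    E ⇌ Q, rate k4*(csat - [Q]) (k4 = 1.5 min⁻¹, csat = 53 mM)

Z 0.18 M; E 53 mM (held); time 25 min

- at the start none of Q is dissolved
- run time (flask): 25 min

- the Z.Q standing at 25 min, as a percentage of the Z charged
- the change that raises the amount of Z.Q at 25 min, in percent of the Z charged most ("none" if none brings more than 2 percentage points) (amber / teal / none)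
- amount of Z.Q at 25 min, in percent of the Z charged, after amber

- amber: doubling the transfer coefficient of step 4, all else as stated
- teal: doubling the saturation concentration of E, all else as stated

Your hunch can be priced. With [Q] held at 53 mM, Z would fall pseudo-first-order into Z.Q at 0.0921 min⁻¹, far slower than the transfer at 1.5 min⁻¹, so I solve that saturated flask exactly and correct it. With the exchange of Z and J running back at 0.0184 min⁻¹, Z decays at 0.133 min⁻¹ and 0.0128 min⁻¹, the first carrying a share 0.953, and with the drain to D this gives 42.2 %.

The correction is the feed gap, the fraction of saturation missing from [Q] when the transfer just pays for the coupling at full charge, 20.8 %. The rate goes as the root of [Q] and the gap shrinks with [Z], so over the conversion I take the coupling to run short by about a quarter of the feed gap. Z splits towards Z.Q with share 72.5 %, and after the drain that shortfall costs 0.47 percentage points. So I commit to 41.8 %, and for amber, whose doubled transfer coefficient takes the feed gap to 10.4 %, to 42.0 %. Teal lifts the share to 78.8 %, worth about 2.9 points, more than the 2 points needed, so I choose teal.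

The forecast gave 40.5 % (37 % to 44 %), teal, and 41.7 % (38 % to 45 %), holding that “Transfer of Q is fast compared with its consumption”.

The simulation gives 41.8 %, teal with 3.3 points against 0.24 points for amber, and 42.0 %. The neighbour flask, charged with 0.072 M of Z, has a feed gap of 8.34 %, so its cost is 0.19 points and I reckon 42.0 % for it. The neighbour flask reads 42.0 %.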